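Per litre of the first phase: count every charge and every rate of this run that way.

starting material 0.10 M; reagent in the second phase 0.150 M; time 2.5 h; volume of the second phase over the first 0.25

    reagent in the reaction phase ⇌ reagent in the second phase, rate k1*([reagent in the reaction phase] - [reagent in the second phase]/K1) per volume of the first phase (K1 = 0.40, k1 = 0.010 /s)
    starting material + reagent in the reaction phase → target (k2 = 0.0074 /M/s)
    target ⇌ product in the second phase, rate k3*([target] - [product in the second phase]/K3) per volume of the first phase (K3 = 27, k3 = 2.2 × 10⁻⁴ /s)
    target → decomposed product (k4 = 2.7 × 10⁻⁴ /s)
    target ⇌ isomer of the product (K5 = 13, k5 = 6.0 × 10⁻⁴ /s)

- amounts and yields of target count product in the second phase too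
- in the second phase: reagent in the second phase, product in the second phase; everything else is in the first
- charges count per volume of the first phase; a concentration in a rate is the amount of a species over the volume of its own phase; every rate counts per litre of the first phase
- run time (flask): 2.5 h

- target and product in the second phase together at 2.5 h, in percent of the starting material charged
- the change that raises the amount of target and product in the second phase together at 2.5 h, in percent of the starting material charged most ("none" if none brings more than 2 percentage points) (blue / violet / teal / none)
- amount of target and product in the second phase together at 2.5 h, in percent of the starting material charged, after blue

- blue: doubling the transfer coefficient of step 3, all else as stated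
- violet: doubling the transfer coefficient of step 1, all else as stated
- teal: doubling the amount of reagent in the second phase, all else as stated

Watch the rate of the second step, which makes target. Treat the reagent's transfer as balanced, because its relaxation half-time of 6.30 s is far shorter than the 0.26 h the second step gives the reagent in the reaction phase with the other concentrations as charged. The balance puts a free share of 90.9% of all the reagent in the reaction phase, so once the transfer has balanced, with no starting material yet counted as lost, the flask's rate is 0.363 M/h.

Two factors slow that rate, and they are tied. Each starting material lost takes one reagent with it, so the excess of total reagent over starting material stays 0.0500 M. Starting material is therefore the limiting reagent. Now reckon the excess clock, 1.21 /h: the rate constant of the second step times the free share times the charged excess of reagent, the rate at which the logarithm of total reagent over starting material climbs. That ratio goes from 1.50 to 31.0 in 2.5 h. So [starting material] cuts the rate by a factor of 59.9 and [reagent in the reaction phase] by 2.90, much less. Together they slow it 174-fold, to 0.00209 M/h.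

Expect, then, 1.67% of the starting material unturned at the end, so that nearly all of the charge has gone through the second step. The reckoning stops there. It tells what was made, not what stands, and the half-lives of reaction-phase target, each by its step alone, of 0.32 h towards the isomer (forward rate) and 0.71 h towards decomposed product are short against 2.5 h.

The forecast gave 22.6%, blue as the best change and 29.5% after it, holding that “extra reagent only brings forward a conversion that is already nearly complete”.

The flask gives 22.3%, with blue best at a gain of 8.8 percentage points, reaching 31.1%. Doubling the transfer coefficient of the reagent's step moves the answer by 0 points, and starting material stands at 1.67% at 2.50 h, against the clock's 1.67%. Run the clock on the neighbour charged with 0.40 M of starting material: the excess turns to −0.250 M, the clock to −6.05 /h, and the reagent becomes the limiting one. The ratio of total reagent over starting material falls to 1.00 × 10⁻⁷, which gives 2.27 × 10⁻⁸ M of reagent in the reaction phase, against 2.36 × 10⁻⁸ M in that neighbour at 2.50 h.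

The constants used here stand for no real mixture, and the outcome is calculated.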